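**Retrosynthetic overview**
1. The ferulate C–O bond is cut last (Mitsunobu esterification of ferulic acid with the free chain alcohol). Before that, the chain hydroxyl (benzyl ether) is kept distinct from the C9 hydroxyl and the ring A phenol (silyl ethers).
2. The strategy rests on C3 of the dihydrofuran (ring C), which carries the fused benzene carbon C3a (ring B) and the one-carbon arm C9. This is the pattern left when C4a of a chroman-4-one moves from the carbonyl carbon C4 to C3 and C4 remains as an ester carbon, so the C3–C3a bond is disconnected back to a (2R)-flavanone.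
3. The flavanone comes from 6-(3-benzyloxypropyl)-8-methoxychromone and a pivalate-protected ring A boronic acid by enantioselective palladium-catalysed conjugate addition, which sets C2; C3 is then set from C2 during the ring contraction.
4. The chromone comes from 2'-hydroxy-3'-methoxyacetophenone by bromination, enaminone annulation and B-alkyl Suzuki–Miyaura coupling with allyl benzyl ether.
5. Ring order: rings A and B are bought, the pyranone ring is built on ring B, and ring C arises from it by contraction.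

Key step: step 7

Remark on the chemistry: ring A is the pendant 4-hydroxy-3-methoxyphenyl ring on C2, ring B the fused benzene ring, ring C the dihydrofuran; the target is the (2R,3S)-trans isomer, and the CIP label of C3 changes from R (ester) to S (carbinol) with no change in space.

**Route**

Step 1
Reactants: 1 1-(2-hydroxy-3-methoxyphenyl)ethan-1-one
Product: 2 1-(5-bromo-2-hydroxy-3-methoxyphenyl)ethan-1-one
Conditions: NBS, MeCN, 0 °C → rt
Reagents that add atoms: N-bromosuccinimide, O=C1CCC(=O)N1Br
Why: Electrophilic aromatic bromination: the phenol directs to its only free para position C5 (both ortho positions are substituted), which is also meta to the acetyl group, so one regioisomer is expected.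

Step 2
Reactants: 2 1-(5-bromo-2-hydroxy-3-methoxyphenyl)ethan-1-one
Product: 4 6-bromo-8-methoxy-4H-chromen-4-one, via enaminone 3 (not isolated)
Conditions: DMF-DMA, toluene, 100 °C; then conc. HCl, CH2Cl2, rt
Reagents that add atoms: N,N-dimethylformamide dimethyl acetal, COC(OC)N(C)C
Why: Condensation of the methyl ketone with the amide acetal gives the enaminone, and acid then drives 6-endo oxa-Michael addition of the phenol with loss of dimethylamine (enaminone chromone synthesis).

Step 3
Reactants: 4 6-bromo-8-methoxy-4H-chromen-4-one; 5 allyl benzyl ether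
Product: 7 6-[3-(benzyloxy)propyl]-8-methoxy-4H-chromen-4-one, via B-alkyl-9-BBN 6 (not isolated)
Conditions: 5 (1.3 equiv), 9-BBN (1.2 equiv), THF, 0 °C → rt; then 4, Pd(dppf)Cl2 (5 mol%), aq. K3PO4, DMF, 50 °C
Reagents that add atoms: none
Why: Anti-Markovnikov hydroboration of the terminal alkene followed by B-alkyl Suzuki–Miyaura coupling, in which zerovalent palladium inserts into the C6–Br bond and the primary alkyl group is transferred from the borate; the mild phosphate base at 50 °C should spare the pyranone ring.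

Step 4
Reactants: 8 2-methoxy-4-(4,4,5,5-tetramethyl-1,3,2-dioxaborolan-2-yl)phenol
Product: 9 2-methoxy-4-(4,4,5,5-tetramethyl-1,3,2-dioxaborolan-2-yl)phenyl pivalate
Conditions: PivCl, Et3N, DMAP (cat.), CH2Cl2, 0 °C → rt
Reagents that add atoms: pivaloyl chloride, CC(C)(C)C(=O)Cl
Why: DMAP-catalysed acylation of the phenol; the hindered pivalate is chosen because it should survive the acidic methanolic medium of step 7 and lowers the electron density of ring A.

Step 5
Reactants: 9 2-methoxy-4-(4,4,5,5-tetramethyl-1,3,2-dioxaborolan-2-yl)phenyl pivalate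
Product: 10 [3-methoxy-4-(pivaloyloxy)phenyl]boronic acid
Conditions: NaIO4, NH4OAc, acetone/H2O, rt
Reagents that add atoms: water, O
Why: Oxidative deprotection of a pinacol boronate: periodate cleaves the pinacol released on hydrolysis to acetone and so pulls the equilibrium to the free boronic acid, which transmetalates to palladium far more readily than the ester.

Step 6
Reactants: 7 6-[3-(benzyloxy)propyl]-8-methoxy-4H-chromen-4-one; 10 [3-methoxy-4-(pivaloyloxy)phenyl]boronic acid
Product: 11 (2R)-6-[3-(benzyloxy)propyl]-8-methoxy-2-[3-methoxy-4-(pivaloyloxy)phenyl]chroman-4-one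
Conditions: Pd(OCOCF3)2 (5 mol%), (S)-t-Bu-PyOx (6 mol%), NH4PF6 (30 mol%), H2O (5 equiv), ClCH2CH2Cl, 60 °C
Reagents that add atoms: none
Why: Enantioselective conjugate addition of an arylboronic acid to a chromone under cationic divalent palladium/pyridine-oxazoline catalysis (transmetalation, face-selective carbopalladation of C2=C3, protonolysis of the palladium enolate); the tert-butyl group of the (S)-ligand blocks one enone face and, by the sense it shows with β-substituted cyclic enones, should set C2 as R (to be confirmed on 11 before scale-up), while the redox-neutral cycle leaves the ester and the benzyl ether alone.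

Step 7
Reactants: 11 (2R)-6-[3-(benzyloxy)propyl]-8-methoxy-2-[3-methoxy-4-(pivaloyloxy)phenyl]chroman-4-one
Product: 15 methyl (2R,3R)-5-[3-(benzyloxy)propyl]-7-methoxy-2-[3-methoxy-4-(pivaloyloxy)phenyl]-2,3-dihydrobenzofuran-3-carboxylate, via methyl enol ether 12 (not isolated), via C3 iodane ketal 13 (not isolated), via trimethyl ortho ester 14 (not isolated)
Conditions: PhI(OAc)2 (1.2 equiv), conc. H2SO4, HC(OMe)3, 0 °C → rt; aq. NaHCO3 work-up
Reagents that add atoms: trimethyl orthoformate, COC(OC)OC; water, O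
Why: Acid and the orthoformate turn the C4 ketone into methyl enol ether 12, which trivalent iodine attacks at C3 on the face away from the C2 aryl group, and methanol traps the oxocarbenium ion as the C4 dimethyl ketal 13 with the iodane equatorial. The ring B carbon C4a, antiperiplanar to the C3–I bond, then shifts from C4 to C3 with expulsion of iodobenzene, and the dimethoxycarbenium ion left at the old C4 is captured as ortho ester 14, which aqueous work-up hydrolyses to methyl ester 15. This is the known oxidative ring contraction of flavanones to methyl trans-2-aryl-2,3-dihydrobenzofuran-3-carboxylates with PhI(OAc)2 in trimethyl orthoformate, a 1,2-aryl shift of the semipinacol kind. Ring C is therefore not closed by a cyclisation: the six-membered pyranone contracts to the five-membered ring as the C3–C3a bond forms (flavanone C4a becomes C3a) and C4 is extruded as the exocyclic ester carbon C9. The new stereocenter C3 is controlled by C2, since anti iodination followed by migration with inversion places the ester trans to the aryl group, which is also the more stable epimer of this enolisable center, while C2 itself is never touched. The step needs migration of C4a rather than of the C2 aryl group (which would lead to an isoflavone) or loss of HX to a flavone: the donor O1 ortho to C4a and the two ketal oxygens favour the C4a shift, and the pivalate makes ring A a poor migrating group and less prone to oxidation.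

Step 8
Reactants: 15 methyl (2R,3R)-5-[3-(benzyloxy)propyl]-7-methoxy-2-[3-methoxy-4-(pivaloyloxy)phenyl]-2,3-dihydrobenzofuran-3-carboxylate
Product: 16 4-[(2R,3S)-5-[3-(benzyloxy)propyl]-3-(hydroxymethyl)-7-methoxy-2,3-dihydrobenzofuran-2-yl]-2-methoxyphenol
Conditions: LiAlH4, THF, 0 °C; aq. potassium sodium tartrate work-up
Reagents that add atoms: none
Why: Hydride reduction of the methyl ester to the C9 carbinol with simultaneous reductive cleavage of the aryl pivalate; no stereocenter is touched at 0 °C and the cyclic benzylic ether is inert to hydride.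

Step 9
Reactants: 16 4-[(2R,3S)-5-[3-(benzyloxy)propyl]-3-(hydroxymethyl)-7-methoxy-2,3-dihydrobenzofuran-2-yl]-2-methoxyphenol
Product: 17 (2R,3S)-5-[3-(benzyloxy)propyl]-2-[4-(tert-butyldimethylsilyloxy)-3-methoxyphenyl]-3-[(tert-butyldimethylsilyloxy)methyl]-7-methoxy-2,3-dihydrobenzofuran
Conditions: TBSCl, imidazole, DMF, rt
Reagents that add atoms: tert-butyldimethylsilyl chloride, CC(C)(C)[Si](C)(C)Cl
Why: Silylation of both the phenol and the primary alcohol, so that only the chain oxygen remains masked as a benzyl ether.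

Step 10
Reactants: 17 (2R,3S)-5-[3-(benzyloxy)propyl]-2-[4-(tert-butyldimethylsilyloxy)-3-methoxyphenyl]-3-[(tert-butyldimethylsilyloxy)methyl]-7-methoxy-2,3-dihydrobenzofuran
Product: 18 3-[(2R,3S)-2-[4-(tert-butyldimethylsilyloxy)-3-methoxyphenyl]-3-[(tert-butyldimethylsilyloxy)methyl]-7-methoxy-2,3-dihydrobenzofuran-5-yl]propan-1-ol
Conditions: H2 (1 atm), Pd/C, EtOAc, rt
Reagents that add atoms: none
Why: Hydrogenolysis of the primary benzyl ether on Pd/C; at 1 atm in EtOAc and stopped at full conversion it should leave both silyl ethers and the C2–O1 benzylic aryl ether of ring C, which is secondary and hindered by the C3 substituent.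

Step 11
Reactants: 18 3-[(2R,3S)-2-[4-(tert-butyldimethylsilyloxy)-3-methoxyphenyl]-3-[(tert-butyldimethylsilyloxy)methyl]-7-methoxy-2,3-dihydrobenzofuran-5-yl]propan-1-ol; 19 ferulic acid
Product: 20 3-[(2R,3S)-2-[4-(tert-butyldimethylsilyloxy)-3-methoxyphenyl]-3-[(tert-butyldimethylsilyloxy)methyl]-7-methoxy-2,3-dihydrobenzofuran-5-yl]propyl (E)-3-(4-hydroxy-3-methoxyphenyl)prop-2-enoate
Conditions: 19, PPh3, DIAD, THF, 0 °C → rt
Reagents that add atoms: none
Why: Mitsunobu esterification: the carboxylic acid is far more acidic than the phenol of 19 and is the only pronucleophile engaged, so the unprotected phenolic acid should esterify the primary alkoxyphosphonium ion chemoselectively; the carbinol is primary and no stereocenter is involved.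

Step 12
Reactants: 20 3-[(2R,3S)-2-[4-(tert-butyldimethylsilyloxy)-3-methoxyphenyl]-3-[(tert-butyldimethylsilyloxy)methyl]-7-methoxy-2,3-dihydrobenzofuran-5-yl]propyl (E)-3-(4-hydroxy-3-methoxyphenyl)prop-2-enoate
Product: 21 3-[(2R,3S)-2-(4-hydroxy-3-methoxyphenyl)-3-(hydroxymethyl)-7-methoxy-2,3-dihydrobenzofuran-5-yl]propyl (E)-3-(4-hydroxy-3-methoxyphenyl)prop-2-enoate (CNP0149450.1)
Conditions: TBAF, AcOH, THF, 0 °C → rt
Reagents that add atoms: none
Why: Fluoride-induced cleavage of the aryl and the primary alkyl silyl ether; acetic acid buffers the phenoxides so that the cinnamate ester is neither hydrolysed nor transesterified.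

**Compound list**
1 | 1-(2-hydroxy-3-methoxyphenyl)ethan-1-one | CC(=O)c1cccc(OC)c1O | starting material
2 | 1-(5-bromo-2-hydroxy-3-methoxyphenyl)ethan-1-one | CC(=O)c1cc(Br)cc(OC)c1O | intermediate
3 | (E)-1-(5-bromo-2-hydroxy-3-methoxyphenyl)-3-(dimethylamino)prop-2-en-1-one | CN(C)/C=C/C(=O)c1cc(Br)cc(OC)c1O | intermediate
4 | 6-bromo-8-methoxy-4H-chromen-4-one | O=c1ccoc2c(OC)cc(Br)cc12 | intermediate
5 | allyl benzyl ether | C=CCOCc1ccccc1 | starting material
6 | 9-[3-(benzyloxy)propyl]-9-borabicyclo[3.3.1]nonane | c1ccccc1COCCCB1C2CCCC1CCC2 | intermediate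
7 | 6-[3-(benzyloxy)propyl]-8-methoxy-4H-chromen-4-one | O(Cc1ccccc1)CCCc2cc(OC)c3occc(=O)c3c2 | intermediate
8 | 2-methoxy-4-(4,4,5,5-tetramethyl-1,3,2-dioxaborolan-2-yl)phenol | COc1cc(B2OC(C)(C)C(C)(C)O2)ccc1O | starting material
9 | 2-methoxy-4-(4,4,5,5-tetramethyl-1,3,2-dioxaborolan-2-yl)phenyl pivalate | COc1cc(B2OC(C)(C)C(C)(C)O2)ccc1OC(=O)C(C)(C)C | intermediate
10 | [3-methoxy-4-(pivaloyloxy)phenyl]boronic acid | COc1cc(B(O)O)ccc1OC(=O)C(C)(C)C | intermediate
11 | (2R)-6-[3-(benzyloxy)propyl]-8-methoxy-2-[3-methoxy-4-(pivaloyloxy)phenyl]chroman-4-one | O(Cc1ccccc1)CCCc2cc(OC)c3c(c2)C(=O)C[C@H](c2ccc(OC(=O)C(C)(C)C)c(OC)c2)O3 | intermediate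
12 | (2R)-6-[3-(benzyloxy)propyl]-4,8-dimethoxy-2-[3-methoxy-4-(pivaloyloxy)phenyl]-2H-chromene | O(Cc1ccccc1)CCCc2cc(OC)c3c(c2)C(OC)=C[C@H](c2ccc(OC(=O)C(C)(C)C)c(OC)c2)O3 | intermediate
13 | 3-[acetoxy(phenyl)iodanyl]-6-[3-(benzyloxy)propyl]-4,4,8-trimethoxy-2-[3-methoxy-4-(pivaloyloxy)phenyl]chromane, C2 in space as in 11, iodine trans to the C2 aryl group (2S,3S by CIP) | O(Cc1ccccc1)CCCc2cc(OC)c3c(c2)C(OC)(OC)[C@@H](I(OC(C)=O)c2ccccc2)[C@H](c2ccc(OC(=O)C(C)(C)C)c(OC)c2)O3 | intermediate
14 | (2R,3R)-5-[3-(benzyloxy)propyl]-7-methoxy-2-[3-methoxy-4-(pivaloyloxy)phenyl]-3-(trimethoxymethyl)-2,3-dihydrobenzofuran (trans) | O(Cc1ccccc1)CCCc2cc(OC)c3c(c2)[C@@H](C(OC)(OC)OC)[C@H](c2ccc(OC(=O)C(C)(C)C)c(OC)c2)O3 | intermediate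
15 | methyl (2R,3R)-5-[3-(benzyloxy)propyl]-7-methoxy-2-[3-methoxy-4-(pivaloyloxy)phenyl]-2,3-dihydrobenzofuran-3-carboxylate (trans) | O(Cc1ccccc1)CCCc2cc(OC)c3c(c2)[C@@H](C(=O)OC)[C@H](c2ccc(OC(=O)C(C)(C)C)c(OC)c2)O3 | intermediate
16 | 4-[(2R,3S)-5-[3-(benzyloxy)propyl]-3-(hydroxymethyl)-7-methoxy-2,3-dihydrobenzofuran-2-yl]-2-methoxyphenol | O(Cc1ccccc1)CCCc2cc(OC)c3c(c2)[C@@H](CO)[C@H](c2ccc(O)c(OC)c2)O3 | intermediate
17 | (2R,3S)-5-[3-(benzyloxy)propyl]-2-[4-(tert-butyldimethylsilyloxy)-3-methoxyphenyl]-3-[(tert-butyldimethylsilyloxy)methyl]-7-methoxy-2,3-dihydrobenzofuran | O(Cc1ccccc1)CCCc2cc(OC)c3c(c2)[C@@H](CO[Si](C)(C)C(C)(C)C)[C@H](c2ccc(O[Si](C)(C)C(C)(C)C)c(OC)c2)O3 | intermediate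
18 | 3-[(2R,3S)-2-[4-(tert-butyldimethylsilyloxy)-3-methoxyphenyl]-3-[(tert-butyldimethylsilyloxy)methyl]-7-methoxy-2,3-dihydrobenzofuran-5-yl]propan-1-ol | OCCCc1cc(OC)c2c(c1)[C@@H](CO[Si](C)(C)C(C)(C)C)[C@H](c1ccc(O[Si](C)(C)C(C)(C)C)c(OC)c1)O2 | intermediate
19 | ferulic acid, (E)-3-(4-hydroxy-3-methoxyphenyl)prop-2-enoic acid | COc1cc(/C=C/C(=O)O)ccc1O | starting material
20 | 3-[(2R,3S)-2-[4-(tert-butyldimethylsilyloxy)-3-methoxyphenyl]-3-[(tert-butyldimethylsilyloxy)methyl]-7-methoxy-2,3-dihydrobenzofuran-5-yl]propyl (E)-3-(4-hydroxy-3-methoxyphenyl)prop-2-enoate | COc1cc(/C=C/C(=O)OCCCc2cc(OC)c3c(c2)[C@@H](CO[Si](C)(C)C(C)(C)C)[C@H](c2ccc(O[Si](C)(C)C(C)(C)C)c(OC)c2)O3)ccc1O | intermediate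
21 | 3-[(2R,3S)-2-(4-hydroxy-3-methoxyphenyl)-3-(hydroxymethyl)-7-methoxy-2,3-dihydrobenzofuran-5-yl]propyl (E)-3-(4-hydroxy-3-methoxyphenyl)prop-2-enoate | COc1cc(/C=C/C(=O)OCCCc2cc(OC)c3c(c2)[C@@H](CO)[C@H](c2ccc(O)c(OC)c2)O3)ccc1O | target

**Step count**
Total: 12 steps. Longest linear sequence: 10 steps (steps 1, 2, 3, 6, 7, 8, 9, 10, 11, 12); steps 4 and 5 make the boronic acid branch.

**Steps most likely to fail**

Step 7. The iodane may collapse by other paths: shift of the C2 aryl group instead of C4a, elimination to the flavone, simple α-methoxylation, or oxidative attack on the electron-rich ring B. Fallback, from 11 back to 15: the same C4a shift is brought about through a ketene in a Wolff ring contraction. Ketone 11 is acylated at C3 (LiHMDS, CF3CO2CH2CF3, THF, −78 °C, kept cold so that the enolate does not open ring C) to the 3-trifluoroacetyl flavanone F1. Detrifluoroacetylative diazo transfer (MsN3, Et3N, MeCN, rt) should give the 3-diazo flavanone F2. Irradiation in MeOH should expel nitrogen with migration of C4a to C3 and give the ring-contracted ketene F3, which methanol traps as the methyl ester. Any cis ester F4 formed on protonation is equilibrated to the trans ester 15 with DBU in CH2Cl2.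

Step 6. Carbopalladation of the 8-methoxy chromone may be slow, so that protodeboronation or homocoupling of the boronic acid takes over, or the facial discrimination may be insufficient. Fallback, from 7 and 10 back to 11: the addition is run without asymmetric induction (Pd(OCOCF3)2, 2,2'-bipyridine, NH4PF6, H2O, ClCH2CH2Cl, 60 °C) to give the racemic flavanone F5. F5 is then resolved kinetically by asymmetric transfer hydrogenation (RuCl(p-cymene)[(S,S)-TsDPEN], HCO2H/Et3N, EtOAc, rt, stopped near half conversion). The (2S) ketone is expected to be reduced to the (2S,4S)-cis-flavan-4-ol F6, and the unreacted (2R) ketone 11 is separated by chromatography.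

Step 3. Aqueous base may open the C2-unsubstituted pyranone ring, or residual borane may reduce the enone, before cross-coupling is complete. Fallback, from 4 back to 7: a base-free Negishi coupling. Commercial benzyl 3-bromopropyl ether is converted with zinc dust and LiCl in THF into [3-(benzyloxy)propyl]zinc bromide F7, which is coupled with 4 (Pd(OAc)2, SPhos, THF, rt → 50 °C) to give 7 directly.

**Further compounds**
F1 | step 7 | 6-[3-(benzyloxy)propyl]-8-methoxy-2-[3-methoxy-4-(pivaloyloxy)phenyl]-3-(trifluoroacetyl)chroman-4-one, C2 in space as in 11, C3 unassigned | O(Cc1ccccc1)CCCc2cc(OC)c3c(c2)C(=O)C(C(=O)C(F)(F)F)[C@H](c2ccc(OC(=O)C(C)(C)C)c(OC)c2)O3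
F2 | step 7 | 6-[3-(benzyloxy)propyl]-3-diazo-8-methoxy-2-[3-methoxy-4-(pivaloyloxy)phenyl]chroman-4-one, C2 in space as in 11 | O(Cc1ccccc1)CCCc2cc(OC)c3c(c2)C(=O)C(=[N+]=[N-])[C@H](c2ccc(OC(=O)C(C)(C)C)c(OC)c2)O3
F3 | step 7 | {5-[3-(benzyloxy)propyl]-7-methoxy-2-[3-methoxy-4-(pivaloyloxy)phenyl]benzofuran-3(2H)-ylidene}methanone (ring-contracted ketene), C2 in space as in 11 | O(Cc1ccccc1)CCCc2cc(OC)c3c(c2)C(=C=O)[C@H](c2ccc(OC(=O)C(C)(C)C)c(OC)c2)O3
F4 | step 7 | methyl (2R,3S)-5-[3-(benzyloxy)propyl]-7-methoxy-2-[3-methoxy-4-(pivaloyloxy)phenyl]-2,3-dihydrobenzofuran-3-carboxylate (cis epimer of 15) | O(Cc1ccccc1)CCCc2cc(OC)c3c(c2)[C@H](C(=O)OC)[C@H](c2ccc(OC(=O)C(C)(C)C)c(OC)c2)O3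
F5 | step 6 | racemic 6-[3-(benzyloxy)propyl]-8-methoxy-2-[3-methoxy-4-(pivaloyloxy)phenyl]chroman-4-one | O(Cc1ccccc1)CCCc2cc(OC)c3c(c2)C(=O)CC(c2ccc(OC(=O)C(C)(C)C)c(OC)c2)O3
F6 | step 6 | (2S,4S)-6-[3-(benzyloxy)propyl]-8-methoxy-2-[3-methoxy-4-(pivaloyloxy)phenyl]chroman-4-ol (cis) | O(Cc1ccccc1)CCCc2cc(OC)c3c(c2)[C@@H](O)C[C@@H](c2ccc(OC(=O)C(C)(C)C)c(OC)c2)O3
F7 | step 3 | [3-(benzyloxy)propyl]zinc bromide | Br[Zn]CCCOCc1ccccc1
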